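**Retrosynthetic overview**
- The C16–C17 bond is cut last: a Stille coupling joins a (Z)-dienyl iodide to a 4-stannylbutenolide, so the butenolide ring is bought, not built.
- The E-trisubstituted olefin (CH2OH trans to the diene) comes from a Wittig reaction of an α-alkylated ester ylide with (Z)-3-iodoacrolein, followed by ester reduction.
- The ylide is made by C-alkylation with a homoallylic iodide (12-iodo-11-homodrim-8-ene) that already carries both stereocentres.
- That iodide comes from unzipping the ether ring of (−)-ambrox; the tetrahydrofuran is a disposable third ring that lets the C8=C9 olefin be placed afterwards under thermodynamic control.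
- Key step: one catalytic asymmetric polyene cyclization of acyclic (3E,7E)-homofarnesol closes ring A, then ring B, then the tetrahydrofuran in a single cascade and sets C5 and C10.

Assumption: the entry is taken to be exactly the given SMILES, read as (4aS,8aS) trans-fused decalin, E at the trisubstituted olefin and Z at the disubstituted olefin.

Shorthand used in names: "decalinyl" = (4aS,8aS)-2,5,5,8a-tetramethyl-3,4,4a,5,6,7,8,8a-octahydronaphthalen-1-yl (trans-fused; 8a-methyl and 4a-H on opposite faces; ring olefin C1=C2).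

**Route**

Step 1
Reactants: 1 (2E,6E)-farnesyl bromide [(2E,6E)-1-bromo-3,7,11-trimethyldodeca-2,6,10-triene]
Product: 3 (3E,7E)-homofarnesol [(3E,7E)-4,8,12-trimethyltrideca-3,7,11-trien-1-ol], via homofarnesyl(isopropoxy)dimethylsilane 2 (not isolated)
Conditions: (i-PrO)Me2SiCH2MgCl (1.5 equiv), Li2CuCl4 (3 mol%), THF, 0 °C → rt; then KF, KHCO3, 30% H2O2, THF/MeOH, rt
Reagents that add atoms: (isopropoxydimethylsilyl)methylmagnesium chloride, CC(C)O[Si](C)(C)C[Mg]Cl; hydrogen peroxide, OO
Why: Copper-catalysed SN2 coupling of the allylic bromide with a hydroxymethyl-anion equivalent leaves both E olefins untouched, and Tamao oxidation of the C–Si bond then gives the primary alcohol; no stereocentre is formed.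

Step 2
Reactants: 3 (3E,7E)-homofarnesol
Product: 4 (−)-ambrox [(3aR,5aS,9aS,9bR)-3a,6,6,9a-tetramethyldodecahydronaphtho[2,1-b]furan]
Conditions: chiral imidodiphosphorimidate Brønsted acid [(3,3′-Ar2-BINOL)P(=NSO2CF3)]2NH, Ar = 3,5-(CF3)2C6H3, the antipode that gives levorotatory 4 (2 mol%), (CF3)3COH, 0 °C, 48 h; recrystallise from MeOH/H2O to raise ee
Reagents that add atoms: none
Why: This is a Brønsted-acid-initiated Stork–Eschenmoser polyene cyclization in which the confined chiral counter-anion selects the face of the terminal olefin that is protonated, the E,E-triene folds chair–chair so that ring A, ring B and then the ether ring close in one cascade, and the hydroxyl traps the C8 cation, giving the trans-fused 5S,10S decalin (C8 and C9 are also set but are erased in step 3).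

Step 3
Reactants: 4 (−)-ambrox
Product: 6 (4aS,8aS)-1-(2-iodoethyl)-2,5,5,8a-tetramethyl-3,4,4a,5,6,7,8,8a-octahydronaphthalene (12-iodo-11-homodrim-8-ene), via ring-opened trimethylsilyl ether 5 (not isolated)
Conditions: Me3SiCl (3 equiv), NaI (3 equiv), MeCN, 0 → 25 °C, 24 h, dark; aq. NaHCO3/Na2S2O3; AgNO3–silica if olefin isomers remain
Reagents that add atoms: iodotrimethylsilane, C[Si](C)(C)I (made in the flask from Me3SiCl and NaI)
Why: Proposed new method: Me3SiI silylates the ether oxygen, the tertiary C8–O bond ionises (SN1), the C8 cation loses a proton under reversible HI catalysis to give the thermodynamically preferred tetrasubstituted C8=C9 olefin (as in the Zaitsev-selective E1 dehydration of 8α-hydroxydrimanes with PPh3/I2), and a second Me3SiI converts the primary silyl ether into the iodide by SN2, the closest known reaction being Me3SiI cleavage of dialkyl ethers to alkyl iodides; C5 and C10 are not touched.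

Step 4
Reactants: 6 12-iodo-11-homodrim-8-ene; 7 ethyl (triphenylphosphoranylidene)acetate (Ph3P=CHCO2Et)
Product: 9 ethyl 4-(decalinyl)-2-(triphenyl-λ5-phosphanylidene)butanoate, via alkylated phosphonium iodide 8 (not isolated)
Conditions: 7 (2.5 equiv), MeCN, 80 °C, 36 h; filter off the phosphonium salt, concentrate
Reagents that add atoms: none
Why: C-alkylation of a stabilised phosphorus ylide by a primary iodide (SN2) is followed by transylidation with the second equivalent of ylide, and this weakly basic nucleophile is chosen because it should not eliminate HI from the homoallylic iodide; no stereocentre of consequence is formed.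

Step 5
Reactants: 9 the α-alkylated ylide; 10 ethyl (Z)-3-iodoacrylate
Product: 12 ethyl (2E,4Z)-5-iodo-2-[2-(decalinyl)ethyl]penta-2,4-dienoate, via (Z)-3-iodoacrolein 11 (not isolated)
Conditions: 10, i-Bu2AlH (1.05 equiv), CH2Cl2, −78 °C, 30 min; then 9, −78 → 0 °C, dark; aq. KNaC4H4O6
Reagents that add atoms: none
Why: Half-reduction of the ester to the aldehyde at −78 °C and an in-flask Wittig reaction with the α-branched stabilised ylide give the E-trisubstituted enoate (ester trans to the new vinyl group, so the decalinyl-ethyl chain is cis to it), and the Z-vinyl iodide survives because the labile aldehyde never leaves the cold solution.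

Step 6
Reactants: 12 the (2E,4Z)-iododienoate
Product: 13 (2E,4Z)-5-iodo-2-[2-(decalinyl)ethyl]penta-2,4-dien-1-ol
Conditions: i-Bu2AlH (2.3 equiv), CH2Cl2, −78 °C, 1 h; aq. KNaC4H4O6
Reagents that add atoms: none
Why: 1,2-Reduction of the conjugated ester by i-Bu2AlH at low temperature gives the allylic alcohol without touching the vinyl iodide or either olefin geometry.

Step 7
Reactants: 14 4-bromofuran-2(5H)-one
Product: 15 4-(tributylstannyl)furan-2(5H)-one
Conditions: (Bu3Sn)2 (1.3 equiv), Pd(PPh3)4 (5 mol%), toluene, 90 °C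
Reagents that add atoms: hexabutylditin, CCCC[Sn](CCCC)(CCCC)[Sn](CCCC)(CCCC)CCCC
Why: Palladium-catalysed stannylation of a vinyl bromide with a distannane (oxidative addition, Sn–Sn transmetalation, reductive elimination) turns the electrophilic β-bromobutenolide into its Stille nucleophile.

Step 8
Reactants: 13 the (2E,4Z)-iododienol; 15 4-(tributylstannyl)furan-2(5H)-one
Product: 16 4-[(1Z,3E)-4-(hydroxymethyl)-6-(decalinyl)hexa-1,3-dien-1-yl]furan-2(5H)-one (target)
Conditions: Pd2(dba)3 (2.5 mol%), AsPh3 (20 mol%), DMF, 25 °C, dark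
Reagents that add atoms: none
Why: Stille cross-coupling of a vinyl iodide with a vinylstannane goes with retention at both sp2 carbons at room temperature and tolerates the free allylic alcohol and the lactone, so it delivers the 1Z,3E-dienylbutenolide directly.

**Compound list**
1 | (2E,6E)-farnesyl bromide | CC(C)=CCC/C(C)=C/CC/C(C)=C/CBr | starting material
2 | [(3E,7E)-4,8,12-trimethyltrideca-3,7,11-trien-1-yl](isopropoxy)dimethylsilane | CC(C)=CCC/C(C)=C/CC/C(C)=C/CC[Si](C)(C)OC(C)C | intermediate (not isolated)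
3 | (3E,7E)-4,8,12-trimethyltrideca-3,7,11-trien-1-ol (homofarnesol) | CC(C)=CCC/C(C)=C/CC/C(C)=C/CCO | intermediate
4 | (3aR,5aS,9aS,9bR)-3a,6,6,9a-tetramethyldodecahydronaphtho[2,1-b]furan, (−)-ambrox | C[C@@]12CC[C@H]3C(C)(C)CCC[C@]3(C)[C@H]1CCO2 | intermediate
5 | (4aS,8aS)-2,5,5,8a-tetramethyl-1-[2-(trimethylsilyloxy)ethyl]-3,4,4a,5,6,7,8,8a-octahydronaphthalene | CC1=C(CCO[Si](C)(C)C)[C@@]2(C)CCCC(C)(C)[C@@H]2CC1 | intermediate (not isolated)
6 | (4aS,8aS)-1-(2-iodoethyl)-2,5,5,8a-tetramethyl-3,4,4a,5,6,7,8,8a-octahydronaphthalene | CC1=C(CCI)[C@@]2(C)CCCC(C)(C)[C@@H]2CC1 | intermediate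
7 | ethyl (triphenylphosphoranylidene)acetate | CCOC(=O)C=P(c1ccccc1)(c1ccccc1)c1ccccc1 | starting material
8 | {1-ethoxy-1-oxo-4-[(4aS,8aS)-2,5,5,8a-tetramethyl-3,4,4a,5,6,7,8,8a-octahydronaphthalen-1-yl]butan-2-yl}triphenylphosphonium iodide (both C2 epimers) | CC1=C(CCC(C(=O)OCC)[P+](c3ccccc3)(c3ccccc3)c3ccccc3)[C@@]2(C)CCCC(C)(C)[C@@H]2CC1.[I-] | intermediate (not isolated)
9 | ethyl 4-[(4aS,8aS)-2,5,5,8a-tetramethyl-3,4,4a,5,6,7,8,8a-octahydronaphthalen-1-yl]-2-(triphenyl-λ5-phosphanylidene)butanoate | CC1=C(CCC(C(=O)OCC)=P(c3ccccc3)(c3ccccc3)c3ccccc3)[C@@]2(C)CCCC(C)(C)[C@@H]2CC1 | intermediate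
10 | ethyl (Z)-3-iodoacrylate | CCOC(=O)/C=C\I | starting material
11 | (Z)-3-iodoprop-2-enal | O=C/C=C\I | intermediate (not isolated)
12 | ethyl (2E,4Z)-5-iodo-2-{2-[(4aS,8aS)-2,5,5,8a-tetramethyl-3,4,4a,5,6,7,8,8a-octahydronaphthalen-1-yl]ethyl}penta-2,4-dienoate | CC1=C(CC/C(=C\C=C/I)C(=O)OCC)[C@@]2(C)CCCC(C)(C)[C@@H]2CC1 | intermediate
13 | (2E,4Z)-5-iodo-2-{2-[(4aS,8aS)-2,5,5,8a-tetramethyl-3,4,4a,5,6,7,8,8a-octahydronaphthalen-1-yl]ethyl}penta-2,4-dien-1-ol | CC1=C(CC/C(=C\C=C/I)CO)[C@@]2(C)CCCC(C)(C)[C@@H]2CC1 | intermediate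
14 | 4-bromofuran-2(5H)-one | O=C1C=C(Br)CO1 | starting material
15 | 4-(tributylstannyl)furan-2(5H)-one | CCCC[Sn](CCCC)(CCCC)C1=CC(=O)OC1 | intermediate
16 | 4-[(1Z,3E)-4-(hydroxymethyl)-6-[(4aS,8aS)-2,5,5,8a-tetramethyl-3,4,4a,5,6,7,8,8a-octahydronaphthalen-1-yl]hexa-1,3-dien-1-yl]furan-2(5H)-one | CC1=C(CC/C(=C\C=C/C2=CC(=O)OC2)CO)[C@@]2(C)CCCC(C)(C)[C@@H]2CC1 | target

**Count**
Total steps: 8. Longest linear sequence: 7 (steps 1–6 and 8; step 7 prepares the coupling partner).

**Three steps most likely to fail, with fallbacks**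

Step 3 (ether unzipping) is new chemistry. It may stop at the silyl ether, give Δ7 or exocyclic olefin isomers, or let HI trigger a 1,2-methyl shift from C10. The fallback sets out from 4 and returns at 6 by moving the carbon oxidation level instead of cleaving the ether directly. Oxidation of the ether CH2 with RuCl3 (cat.)/NaIO4 gives (+)-sclareolide F1. H2SO4 in MeOH opens the lactone by E1 to methyl 2-(decalinyl)acetate F2, the tetrasubstituted olefin being the main isomer (purified on AgNO3–silica). LiAlH4 reduces it to 2-(decalinyl)ethan-1-ol F3, and I2/PPh3/imidazole converts that into 6.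

Step 4 (ylide alkylation) may be too slow because a stabilised ylide is a poor nucleophile toward an unactivated primary iodide. The fallback sets out from 6 and returns at 12 by switching to phosphonate carbanion chemistry. The sodium salt of triethyl phosphonoacetate (NaH, DMF, 50 °C, excess) is alkylated by 6 to give ethyl 2-(diethoxyphosphoryl)-4-(decalinyl)butanoate F4. A Horner–Wadsworth–Emmons reaction (LiCl, DBU, MeCN, 0 °C) with 11, made from 10 as in step 5, then gives 12.

Step 8 (final Stille coupling) uses an electron-poor stannane that transmetalates slowly, so Z→E leakage, protodestannylation or a 6π-electrocyclization of the product triene on warming could intervene. The fallback sets out from 9 and 14 and returns at 16 by building the Z olefin from an alkyne, with no tin. Wittig reaction of 9 with 3-(trimethylsilyl)propynal gives ethyl (2E)-2-[2-(decalinyl)ethyl]-5-(trimethylsilyl)pent-2-en-4-ynoate F5. i-Bu2AlH reduces it to (2E)-2-[2-(decalinyl)ethyl]-5-(trimethylsilyl)pent-2-en-4-yn-1-ol F6. Desilylative Sonogashira coupling with 14 (PdCl2(PPh3)2, CuI, CsF, Et3N, DMF) gives 4-[(3E)-4-(hydroxymethyl)-6-(decalinyl)hex-3-en-1-yn-1-yl]furan-2(5H)-one F7. cis-Selective semireduction with zinc dust activated by Cu(OAc)2 and AgNO3 in MeOH/H2O then gives 16.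

**Further compounds**
F1 | step 3 | (3aR,5aS,9aS,9bR)-3a,6,6,9a-tetramethyldecahydronaphtho[2,1-b]furan-2(1H)-one, (+)-sclareolide | C[C@@]12CC[C@H]3C(C)(C)CCC[C@]3(C)[C@H]1CC(=O)O2
F2 | step 3 | methyl 2-[(4aS,8aS)-2,5,5,8a-tetramethyl-3,4,4a,5,6,7,8,8a-octahydronaphthalen-1-yl]acetate | CC1=C(CC(=O)OC)[C@@]2(C)CCCC(C)(C)[C@@H]2CC1
F3 | step 3 | 2-[(4aS,8aS)-2,5,5,8a-tetramethyl-3,4,4a,5,6,7,8,8a-octahydronaphthalen-1-yl]ethan-1-ol | CC1=C(CCO)[C@@]2(C)CCCC(C)(C)[C@@H]2CC1
F4 | step 4 | ethyl 2-(diethoxyphosphoryl)-4-[(4aS,8aS)-2,5,5,8a-tetramethyl-3,4,4a,5,6,7,8,8a-octahydronaphthalen-1-yl]butanoate (both C2 epimers) | CC1=C(CCC(C(=O)OCC)P(=O)(OCC)OCC)[C@@]2(C)CCCC(C)(C)[C@@H]2CC1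
F5 | step 8 | ethyl (2E)-2-{2-[(4aS,8aS)-2,5,5,8a-tetramethyl-3,4,4a,5,6,7,8,8a-octahydronaphthalen-1-yl]ethyl}-5-(trimethylsilyl)pent-2-en-4-ynoate | CC1=C(CC/C(=C\C#C[Si](C)(C)C)C(=O)OCC)[C@@]2(C)CCCC(C)(C)[C@@H]2CC1
F6 | step 8 | (2E)-2-{2-[(4aS,8aS)-2,5,5,8a-tetramethyl-3,4,4a,5,6,7,8,8a-octahydronaphthalen-1-yl]ethyl}-5-(trimethylsilyl)pent-2-en-4-yn-1-ol | CC1=C(CC/C(=C\C#C[Si](C)(C)C)CO)[C@@]2(C)CCCC(C)(C)[C@@H]2CC1
F7 | step 8 | 4-[(3E)-4-(hydroxymethyl)-6-[(4aS,8aS)-2,5,5,8a-tetramethyl-3,4,4a,5,6,7,8,8a-octahydronaphthalen-1-yl]hex-3-en-1-yn-1-yl]furan-2(5H)-one | CC1=C(CC/C(=C\C#CC3=CC(=O)OC3)CO)[C@@]2(C)CCCC(C)(C)[C@@H]2CC1
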